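**Retrosynthetic overview**

1. The plan rests on ring B (C1'–C6'). Its three substituents are the chromone C2 on C1', the free OH on C3' and the OMe on C4'. They map onto an alkyne carbon, onto C2 (next to the ring oxygen) and onto C3–OMe of 3-methoxyfuran, so ring B can be built de novo with its phenol already unmasked.
2. Gardenin D ⇒ its 5-O-methyl ether (BCl3 cleaves the ether peri to C4=O) ⇒ 2-ethynyl-5,6,7,8-tetramethoxychromone + 3-methoxyfuran ([4+2], then aromatising bridge opening; bonds C2'–C3' and C1'–C6').
3. Ethynylchromone ⇒ chromone-2-carbaldehyde ⇒ 2-hydroxymethylchromone ⇒ chromone-2-carboxylate. The homologation is an aprotic Colvin reaction; carbonate/methanol conditions are avoided because methanol adds to conjugated aldehydes and enynones of this kind.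
4. Chromone-2-carboxylate ⇒ 2-hydroxy-3,4,5,6-tetramethoxyacetophenone + diethyl oxalate. The acetophenone ⇒ 2,3,4,5-tetramethoxyphenol ⇒ 1,2,3,4-tetramethoxybenzene, which lacks the fifth ring oxygen (added by lithiation–borylation–oxidation).
5. Ring order: A is bought, C is closed in step 3, B is closed in step 7. The target has no stereocentre.

Key step: step 7

Assumption: 1,2,3,4-tetramethoxybenzene and 3-methoxyfuran are taken as catalogue compounds, and the furan is distilled from K2CO3 just before use because traces of acid hydrolyse its enol ether.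

**Step 1**
Reactants: 1 1,2,3,4-tetramethoxybenzene
Product: 4 2,3,4,5-tetramethoxyphenol, via aryllithium 2 (not isolated), via dimethyl arylboronate 3 (not isolated)
Conditions: n-BuLi, TMEDA, THF, 0 °C; B(OMe)3, −78 °C → rt; AcOH, 30% aq. H2O2, 0 °C → rt
Reagents that add atoms: hydrogen peroxide, OO
Why: Directed ortho-metalation followed by borylation and boronate oxidation: a flanking methoxy group (with TMEDA) steers n-BuLi to one of the two symmetry-equivalent ring C–H bonds, and the peroxide-induced 1,2-aryl shift from boron to oxygen installs the fifth ring-A oxygen under mildly acidic conditions that spare the electron-rich phenol.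

**Step 2**
Reactants: 4 2,3,4,5-tetramethoxyphenol
Product: 5 1-(2-hydroxy-3,4,5,6-tetramethoxyphenyl)ethan-1-one
Conditions: AcOH, BF3·OEt2, 80 °C; then H2O
Reagents that add atoms: acetic acid, CC(=O)O
Why: Friedel–Crafts acylation of a phenol with the AcOH/BF3 couple: the single unsubstituted ring carbon lies ortho to the hydroxyl, so only one C-acyl product can form, and the methyl ethers tolerate BF3 at this temperature.

**Step 3**
Reactants: 5 1-(2-hydroxy-3,4,5,6-tetramethoxyphenyl)ethan-1-one; 6 diethyl oxalate
Product: 8 ethyl 5,6,7,8-tetramethoxy-4-oxo-4H-chromene-2-carboxylate, via diketo ester 7 (not isolated)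
Conditions: NaOEt, EtOH, reflux; then conc. HCl, EtOH, 70 °C, short
Reagents that add atoms: none
Why: Crossed Claisen condensation of the methyl ketone enolate with the non-enolisable oxalate gives 7, and acid-catalysed attack of the phenol on the C2 ketone with loss of water (6-exo-trig hemiketalisation, then dehydration) closes ring C, the classical chromone-2-carboxylate synthesis; the acid stage is kept short so that the 5-methoxy group is not solvolysed.

**Step 4**
Reactants: 8 ethyl 5,6,7,8-tetramethoxy-4-oxo-4H-chromene-2-carboxylate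
Product: 9 2-(hydroxymethyl)-5,6,7,8-tetramethoxy-4H-chromen-4-one
Conditions: NaBH4, EtOH, 0 °C
Reagents that add atoms: none
Why: Chemoselective borohydride reduction: the ester sits on the oxygen-bearing C2 of an electron-poor pyranone and is activated like an α-alkoxyacrylate, whereas the C4 carbonyl is a deactivated vinylogous ester, a selectivity established for chromone-2-carboxylates at low temperature.

**Step 5**
Reactants: 9 2-(hydroxymethyl)-5,6,7,8-tetramethoxy-4H-chromen-4-one
Product: 10 5,6,7,8-tetramethoxy-4-oxo-4H-chromene-2-carbaldehyde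
Conditions: MnO2 (activated, excess), CH2Cl2, rt
Reagents that add atoms: none
Why: MnO2 oxidation of an allylic-type primary alcohol, as practised on 2-hydroxymethyl-4-pyranones; the neutral, water-free conditions and work-up by filtration should deliver the hydrate-prone aldehyde without over-oxidation.

**Step 6**
Reactants: 10 5,6,7,8-tetramethoxy-4-oxo-4H-chromene-2-carbaldehyde
Product: 12 2-ethynyl-5,6,7,8-tetramethoxy-4H-chromen-4-one, via lithium alkoxide adduct 11 (not isolated)
Conditions: Me3SiCHN2, LiN(i-Pr)2, THF, −78 °C; add 10, −78 → 0 °C; AcOH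
Reagents that add atoms: trimethylsilyldiazomethane, C[Si](C)(C)C=[N+]=[N-]
Why: Colvin rearrangement: the lithiated silyl diazomethane adds to the aldehyde, by far the most electrophilic carbonyl, to give 11, which on warming loses lithium trimethylsilanolate (Peterson-type) and N2 and undergoes a 1,2-hydride shift to the terminal alkyne, all in an aprotic medium with no alcohol that could add to the conjugated aldehyde or to the enynone product.

**Step 7**
Reactants: 12 2-ethynyl-5,6,7,8-tetramethoxy-4H-chromen-4-one; 13 3-methoxyfuran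
Product: 15 2-(3-hydroxy-4-methoxyphenyl)-5,6,7,8-tetramethoxy-4H-chromen-4-one (5-O-methylgardenin D), via oxanorbornadiene adduct 14 (not isolated)
Conditions: 13 (5 equiv), ZnI2 (20 mol %), 4 Å MS, ClCH2CH2Cl, 60 °C, sealed tube
Reagents that add atoms: none
Why: Proposed new method: ZnI2 bound between the C4 carbonyl oxygen and the 5-methoxy oxygen of 12 lowers the LUMO of the conjugated O=C4–C3=C2–C≡CH chain, so its terminal carbon is the electrophilic end and bonds first to furan C2 (the nucleophilic β-carbon of the C3 enol ether) while furan C5 closes onto the internal alkyne carbon in an asynchronous normal-electron-demand [4+2] cycloaddition, which makes C2'–C3' and C1'–C6' and gives 14. The closest known reaction type is the Diels–Alder addition of alkoxyfurans to propiolates, acetylenedicarboxylates and ynones with aromatising opening of the 7-oxanorbornadiene to a phenol; new here is a terminal alkyne that is activated only vinylogously through a pyranone C=C bond. Ring B is the only ring closed, and it closes by this intermolecular [4+2] mode with the four furan carbons and the two alkyne carbons as its six members. In 14 the zinc salt then ionises the C–O bond at the bridgehead next to the chromonyl-bearing carbon (future C6'), because that cyclohexadienyl cation places charge on the methoxy-bearing C4', whereas the other opening would place charge on the chromone-bearing C1' and none on C4'; loss of the proton from the oxygen-bearing carbon leaves the hydroxyl on C3'. The two bridgehead stereocentres of racemic 14 vanish on aromatisation, so no stereocontrol is required. The step needs reaction at the alkyne and not at C2=C3 (a donor-substituted, trisubstituted vinylogous ester bond whose adduct could not aromatise) and ring closure in preference to proton loss from a first-formed zwitterion, which the aprotic medium and the irreversible aromatisation should secure.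

**Step 8**
Reactants: 15 2-(3-hydroxy-4-methoxyphenyl)-5,6,7,8-tetramethoxy-4H-chromen-4-one
Product: 17 gardenin D (5-hydroxy-2-(3-hydroxy-4-methoxyphenyl)-6,7,8-trimethoxy-4H-chromen-4-one), via bis(dichloroboryl) chelate 16 (not isolated)
Conditions: BCl3 (2.2 equiv), CH2Cl2, −78 → 0 °C; then H2O
Reagents that add atoms: none
Why: Chelation-directed ether cleavage: after one equivalent of BCl3 is consumed by the 3'-phenol, the second binds the C4 carbonyl and the peri 5-methoxy oxygen in a six-membered chelate, so chloride removes only that methyl group, the established way to unmask the 5-hydroxyl of polymethoxyflavones, and hydrolysis of 16 releases both phenols.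

**Compound list**

1 | 1,2,3,4-tetramethoxybenzene | COc1ccc(OC)c(OC)c1OC | starting material
2 | (2,3,4,5-tetramethoxyphenyl)lithium | [Li]c1cc(OC)c(OC)c(OC)c1OC | intermediate
3 | dimethyl (2,3,4,5-tetramethoxyphenyl)boronate | COB(OC)c1cc(OC)c(OC)c(OC)c1OC | intermediate
4 | 2,3,4,5-tetramethoxyphenol | COc1cc(O)c(OC)c(OC)c1OC | intermediate
5 | 1-(2-hydroxy-3,4,5,6-tetramethoxyphenyl)ethan-1-one | CC(=O)c1c(O)c(OC)c(OC)c(OC)c1OC | intermediate
6 | diethyl oxalate | CCOC(=O)C(=O)OCC | starting material
7 | ethyl 4-(2-hydroxy-3,4,5,6-tetramethoxyphenyl)-2,4-dioxobutanoate | CCOC(=O)C(=O)CC(=O)c1c(O)c(OC)c(OC)c(OC)c1OC | intermediate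
8 | ethyl 5,6,7,8-tetramethoxy-4-oxo-4H-chromene-2-carboxylate | CCOC(=O)c1cc(=O)c2c(OC)c(OC)c(OC)c(OC)c2o1 | intermediate
9 | 2-(hydroxymethyl)-5,6,7,8-tetramethoxy-4H-chromen-4-one | OCc1cc(=O)c2c(OC)c(OC)c(OC)c(OC)c2o1 | intermediate
10 | 5,6,7,8-tetramethoxy-4-oxo-4H-chromene-2-carbaldehyde | O=Cc1cc(=O)c2c(OC)c(OC)c(OC)c(OC)c2o1 | intermediate
11 | lithium 2-diazo-1-(5,6,7,8-tetramethoxy-4-oxo-4H-chromen-2-yl)-2-(trimethylsilyl)ethan-1-olate (racemic) | [Li]OC(C(=[N+]=[N-])[Si](C)(C)C)c1cc(=O)c2c(OC)c(OC)c(OC)c(OC)c2o1 | intermediate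
12 | 2-ethynyl-5,6,7,8-tetramethoxy-4H-chromen-4-one | C#Cc1cc(=O)c2c(OC)c(OC)c(OC)c(OC)c2o1 | intermediate
13 | 3-methoxyfuran | COc1ccoc1 | starting material
14 | 2-(5-methoxy-7-oxabicyclo[2.2.1]hepta-2,5-dien-2-yl)-5,6,7,8-tetramethoxy-4H-chromen-4-one (racemic, one enantiomer drawn) | COC1=C[C@@H]2O[C@H]1C=C2c1cc(=O)c2c(OC)c(OC)c(OC)c(OC)c2o1 | intermediate
15 | 2-(3-hydroxy-4-methoxyphenyl)-5,6,7,8-tetramethoxy-4H-chromen-4-one (5-O-methylgardenin D) | COc1ccc(-c2cc(=O)c3c(OC)c(OC)c(OC)c(OC)c3o2)cc1O | intermediate
16 | 5,3'-bis-O-(dichloroboryl) derivative of gardenin D (boron on O5 chelated to the C4 carbonyl) | COc1ccc(-c2cc(=O)c3c(OB(Cl)Cl)c(OC)c(OC)c(OC)c3o2)cc1OB(Cl)Cl | intermediate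
17 | gardenin D | COc1ccc(-c2cc(=O)c3c(O)c(OC)c(OC)c(OC)c3o2)cc1O | target

**Step count**

Total step count: 8. Longest linear sequence: 8 steps (1 → 17); 6 and 13 enter as purchased compounds.

**Steps most likely to fail**

Step 7 (new method).
- What may go wrong:
  - The vinylogously activated alkyne may react too slowly, so the furan is consumed by Lewis-acid-induced oligomerisation first.
  - The first C–C bond may form and a proton then be lost, giving Michael-type substitution at furan C2 instead of closure of the second bond.
  - The adduct may revert before the bridge opens.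
- Fallback (known chemistry, from 5 back to 15): ring B is brought in ready-made.
  - Claisen–Schmidt condensation of 5 with purchased 3-benzyloxy-4-methoxybenzaldehyde (KOH, EtOH, rt) should give (E)-3-[3-(benzyloxy)-4-methoxyphenyl]-1-(2-hydroxy-3,4,5,6-tetramethoxyphenyl)prop-2-en-1-one F1.
  - Oxidative cyclisation (I2 cat., DMSO, 120 °C) should give 2-[3-(benzyloxy)-4-methoxyphenyl]-5,6,7,8-tetramethoxy-4H-chromen-4-one F2.
  - Hydrogenolysis (H2, Pd/C, EtOAc/MeOH) should release 15.

Step 6.
- What may go wrong:
  - The lithiated diazo reagent may add in a conjugate or dipolar fashion across C2=C3 of the pyranone instead of at the aldehyde.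
  - The silanolate released on warming may add to the enynone or open the pyranone ring.
- Fallback (no carbanionic reagent, from 10 back to 12):
  - Dibromo-olefination (CBr4, PPh3, CH2Cl2, 0 °C) should give 2-(2,2-dibromovinyl)-5,6,7,8-tetramethoxy-4H-chromen-4-one F3.
  - Hydrogenolysis of the less hindered C–Br bond (Bu3SnH, Pd(PPh3)4 cat., PhMe, rt) should give (Z)-2-(2-bromovinyl)-5,6,7,8-tetramethoxy-4H-chromen-4-one F4.
  - Anti-elimination with the non-nucleophilic base DBU (CH2Cl2, rt) should give 12.

Step 8.
- What may go wrong: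
  - Boron held on the 3'-oxygen may coordinate the neighbouring 4'-methoxy group and cleave it.
  - A second demethylation may follow at C6 once the 5-O-chelate has formed.
- Fallback (protecting-group detour, from 15 back to 17):
  - Acetylation (Ac2O, pyridine, rt) should give 2-methoxy-5-(5,6,7,8-tetramethoxy-4-oxo-4H-chromen-2-yl)phenyl acetate F5. It has no free phenol to carry boron next to the 4'-methoxy group.
  - BCl3 (1.1 equiv, CH2Cl2, −78 → 0 °C) should then engage only the C4=O/5-OMe site and give 5-(5-hydroxy-6,7,8-trimethoxy-4-oxo-4H-chromen-2-yl)-2-methoxyphenyl acetate F6.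
  - Methanolysis (K2CO3, MeOH, rt) should give 17.

**Further compounds**

F1 | step 7 | (E)-3-[3-(benzyloxy)-4-methoxyphenyl]-1-(2-hydroxy-3,4,5,6-tetramethoxyphenyl)prop-2-en-1-one | COc1ccc(/C=C/C(=O)c2c(O)c(OC)c(OC)c(OC)c2OC)cc1OCc1ccccc1
F2 | step 7 | 2-[3-(benzyloxy)-4-methoxyphenyl]-5,6,7,8-tetramethoxy-4H-chromen-4-one | COc1ccc(-c2cc(=O)c3c(OC)c(OC)c(OC)c(OC)c3o2)cc1OCc1ccccc1
F3 | step 6 | 2-(2,2-dibromovinyl)-5,6,7,8-tetramethoxy-4H-chromen-4-one | BrC(Br)=Cc1cc(=O)c2c(OC)c(OC)c(OC)c(OC)c2o1
F4 | step 6 | (Z)-2-(2-bromovinyl)-5,6,7,8-tetramethoxy-4H-chromen-4-one | Br/C=C\c1cc(=O)c2c(OC)c(OC)c(OC)c(OC)c2o1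
F5 | step 8 | 2-methoxy-5-(5,6,7,8-tetramethoxy-4-oxo-4H-chromen-2-yl)phenyl acetate | COc1ccc(-c2cc(=O)c3c(OC)c(OC)c(OC)c(OC)c3o2)cc1OC(C)=O
F6 | step 8 | 5-(5-hydroxy-6,7,8-trimethoxy-4-oxo-4H-chromen-2-yl)-2-methoxyphenyl acetate | COc1ccc(-c2cc(=O)c3c(O)c(OC)c(OC)c(OC)c3o2)cc1OC(C)=O
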